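A direct plan would take both ether stereocentres from the chiral pool as free carbinols: the arylpropanol A1 (aryl Grignard reagent plus a chiral epoxide) and the lactate-derived hydroxy ketone A2.
Each would be joined to a 2,6-dimethoxyphenol by Mitsunobu etherification, and the aryloxy ketone A3 so formed would be reduced and acetylated.
Its weakest steps would be:
(a) the Mitsunobu etherification of A1, where a di-ortho-substituted phenol must displace an unactivated secondary carbinol next to an electron-rich benzyl group, so elimination to the styrene and aryl participation would cost yield and configuration;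
(b) the Mitsunobu union of A2 with the most advanced phenol, a sluggish redox condensation on precious material whose product A3 has an acidic, epimerisable C8–H;
(c) the hydride reduction of A3, where C7 would depend on chelation by a hindered, weakly basic aryl ether oxygen, so the erythro relation would be left to chance.
It would also spend about a third of its steps on simple phenolic building blocks that can be bought.

**Plan of the new route**
The target is read as a head-to-tail dimer: ring A–O–C8'H(CH3)–C7' and ring B–O–C8H(CH3)–C7 are two copies of one (R)-2-(4-substituted 2,6-dimethoxyphenoxy)propyl unit, so one bromoaryloxypropanol serves twice, once as alkyl electrophile and once as aryl nucleophile.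
Cuts, in retrosynthetic order: C7–C1 of ring C together with the O-acetyl bond (aryl addition to an aldehyde, acetate trapped in the flask); C7'–C4 of ring B (aryl Grignard reagent plus alkyl tosylate); C4 of ring A–propenyl; then O–C8 and O–C8' together in one SN2 on a lactate triflate.
No ring is formed: rings A and B come from one bought bromophenol, ring B is joined to C7' first, and ring C enters last.
Both hindered aryl ether bonds arise by inversion at a carbonyl-activated triflate on a cheap phenol, so no Mitsunobu step, no α-aryloxy ketone and no hydride reduction occur.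
C7 is made by C–C bond formation in which catalyst control and Felkin–Anh control point the same way.

Key step: step 9

Assumption: the bromophenol, the lactate triflate, the propenylboronate and the aryl Grignard solution used below are taken as commercial.

Step 1
Reactants: 1 4-bromo-2,6-dimethoxyphenol; 2 ethyl (2S)-2-{[(trifluoromethyl)sulfonyl]oxy}propanoate
Product: 3 ethyl (2R)-2-(4-bromo-2,6-dimethoxyphenoxy)propanoate
Conditions: K2CO3 (1.5 equiv), MeCN, 0 °C → rt
Reagents that add atoms: none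
Why: Williamson-type SN2 etherification at the carbonyl-activated, highly reactive secondary triflate should go with clean inversion even with the di-ortho-substituted phenoxide, turning (S) of the lactate into the (R) aryl ether that becomes both C8 and C8'.

Step 2
Reactants: 3 ethyl (2R)-2-(4-bromo-2,6-dimethoxyphenoxy)propanoate
Product: 4 (2R)-2-(4-bromo-2,6-dimethoxyphenoxy)propan-1-ol
Conditions: LiBH4 (1.2 equiv), THF, 0 °C → rt; aq. NH4Cl
Reagents that add atoms: none
Why: Chemoselective borohydride reduction of the α-aryloxy ester to the primary alcohol should leave the aryl bromide and the stereocentre untouched.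

Step 3
Reactants: 4 (2R)-2-(4-bromo-2,6-dimethoxyphenoxy)propan-1-ol; 5 4,4,5,5-tetramethyl-2-[(E)-prop-1-enyl]-1,3,2-dioxaborolane
Product: 6 (2R)-2-{2,6-dimethoxy-4-[(E)-prop-1-enyl]phenoxy}propan-1-ol
Conditions: PdCl2(dppf) (3 mol %), K2CO3, 1,4-dioxane/H2O, 80 °C
Reagents that add atoms: none
Why: Suzuki–Miyaura coupling retains the alkene geometry of the boronate through transmetalation and reductive elimination, so the (E)-propenyl group of ring A should enter as a single isomer in the presence of the free hydroxyl group.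

Step 4
Reactants: 6 (2R)-2-{2,6-dimethoxy-4-[(E)-prop-1-enyl]phenoxy}propan-1-ol
Product: 7 (2R)-2-{2,6-dimethoxy-4-[(E)-prop-1-enyl]phenoxy}propyl 4-methylbenzenesulfonate
Conditions: TsCl (1.3 equiv), Et3N, DMAP (cat.), CH2Cl2, 0 °C → rt
Reagents that add atoms: 4-methylbenzenesulfonyl chloride, Cc1ccc(cc1)S(=O)(=O)Cl
Why: O-sulfonylation of the primary alcohol activates C7' for substitution without involving any bond to the stereocentre.

Step 5
Reactants: 4 (2R)-2-(4-bromo-2,6-dimethoxyphenoxy)propan-1-ol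
Product: 8 tert-butyl[(2R)-2-(4-bromo-2,6-dimethoxyphenoxy)propoxy]dimethylsilane
Conditions: TBSCl, imidazole, DMF, rt
Reagents that add atoms: tert-butyldimethylsilyl chloride, CC(C)(C)[Si](C)(C)Cl
Why: Imidazole-promoted O-silylation masks the primary alcohol of the second copy of 4 so that its aryl bromide can be turned into a Grignard reagent.

Step 6
Reactants: 8 tert-butyl[(2R)-2-(4-bromo-2,6-dimethoxyphenoxy)propoxy]dimethylsilane; 7 (2R)-2-{2,6-dimethoxy-4-[(E)-prop-1-enyl]phenoxy}propyl 4-methylbenzenesulfonate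
Product: 10 tert-butyl{(2R)-2-[2,6-dimethoxy-4-((2R)-2-{2,6-dimethoxy-4-[(E)-prop-1-enyl]phenoxy}propyl)phenoxy]propoxy}dimethylsilane, via arylmagnesium bromide 9 (not isolated)
Conditions: 8, Mg (I2 cat.), THF, reflux; then CuI (10 mol %), 7 (0.65 equiv), THF, −20 °C → rt; aq. NH4Cl
Reagents that add atoms: none
Why: Kochi-type copper-catalysed sp2–sp3 cross-coupling of an aryl Grignard reagent with a primary alkyl tosylate forms the C7'–ring B bond by SN2 of the arylcuprate at CH2, a closed-shell path chosen because it touches neither stereocentre and avoids a C7' radical that could expel the aryloxy group.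

Step 7
Reactants: 10 tert-butyl{(2R)-2-[2,6-dimethoxy-4-((2R)-2-{2,6-dimethoxy-4-[(E)-prop-1-enyl]phenoxy}propyl)phenoxy]propoxy}dimethylsilane
Product: 11 (2R)-2-[2,6-dimethoxy-4-((2R)-2-{2,6-dimethoxy-4-[(E)-prop-1-enyl]phenoxy}propyl)phenoxy]propan-1-ol
Conditions: Bu4NF (1.2 equiv), THF, 0 °C → rt
Reagents that add atoms: none
Why: Fluoride-driven desilylation frees the primary alcohol while the aryl ethers and the propenyl group stay inert.

Step 8
Reactants: 11 (2R)-2-[2,6-dimethoxy-4-((2R)-2-{2,6-dimethoxy-4-[(E)-prop-1-enyl]phenoxy}propyl)phenoxy]propan-1-ol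
Product: 12 (2R)-2-[2,6-dimethoxy-4-((2R)-2-{2,6-dimethoxy-4-[(E)-prop-1-enyl]phenoxy}propyl)phenoxy]propanal
Conditions: Dess–Martin periodinane (1.2 equiv), NaHCO3, CH2Cl2, 0 °C → rt; used at once
Reagents that add atoms: none
Why: Dess–Martin oxidation under bicarbonate buffer is neutral and non-enolising, so the α-aryloxy aldehyde should form without loss of the C8 configuration.

Step 9
Reactants: 12 (2R)-2-[2,6-dimethoxy-4-((2R)-2-{2,6-dimethoxy-4-[(E)-prop-1-enyl]phenoxy}propyl)phenoxy]propanal; 13 (3,4,5-trimethoxyphenyl)magnesium bromide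
Product: 16 (1S,2R)-2-{2,6-dimethoxy-4-[(2R)-2-{2,6-dimethoxy-4-[(E)-prop-1-enyl]phenoxy}propyl]phenoxy}-1-(3,4,5-trimethoxyphenyl)propyl acetate, via triisopropoxy(3,4,5-trimethoxyphenyl)titanium 14 (not isolated), via triisopropoxytitanium alkoxide 15 (not isolated)
Conditions: 13 (1.5 equiv), ClTi(OiPr)3, THF, −78 → 0 °C; (S)-H8-BINOL/Ti(OiPr)4 (10 mol %), 12, toluene, 0 °C; then Ac2O, DMAP (cat.), 0 °C → rt
Reagents that add atoms: acetic anhydride, CC(=O)OC(C)=O
Why: Transmetalation of 13 with ClTi(OiPr)3 gives the aryltitanium reagent 14, its aryl group is transferred to the aldehyde carbon C7 inside a binaphtholate-bridged titanium assembly, and the titanium alkoxide 15 is acetylated by Ac2O in the same flask, so the C7–C1 bond to ring C, the C7 stereocentre and the O-acetyl bond arise in one operation and the free carbinol is never handled. The closest known reaction types are the titanium H8-binaphtholate-catalysed asymmetric addition of aryltitanium triisopropoxides to aldehydes and the non-chelation-controlled addition of organotitanium triisopropoxides to α-alkoxy aldehydes. No ring is closed. The new stereocentre C7 (S) is controlled twice in the same sense: the (S)-ligand is chosen, by analogy with (S)-binaphtholate–titanium carbon transfers, to deliver aryl to the Si face (to be confirmed on a model α-aryloxy aldehyde), and the Felkin–Anh arrangement of the (R)-aldehyde (aryloxy group anti to the incoming aryl, attack past the C8 hydrogen and not the methyl group) exposes the same Si face, which gives the erythro (1S,2R) relation. The step needs face selectivity at C7 and no enolisation at C8; the fully alkoxylated tetravalent titanium is too weak a Lewis acid to chelate the hindered, weakly basic ring B ether oxygen (the path to the threo isomer) and too weak a base to deprotonate C8. The (E)-propenyl group, the aryl methyl ethers and the C8' ether are inert to the reagent.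

**Compound list**

1 | 4-bromo-2,6-dimethoxyphenol | COc1cc(Br)cc(OC)c1O | starting material
2 | ethyl (2S)-2-{[(trifluoromethyl)sulfonyl]oxy}propanoate | CCOC(=O)[C@H](C)OS(=O)(=O)C(F)(F)F | starting material
3 | ethyl (2R)-2-(4-bromo-2,6-dimethoxyphenoxy)propanoate | COc1cc(Br)cc(OC)c1O[C@H](C)C(=O)OCC | intermediate
4 | (2R)-2-(4-bromo-2,6-dimethoxyphenoxy)propan-1-ol | COc1cc(Br)cc(OC)c1O[C@H](C)CO | intermediate
5 | 4,4,5,5-tetramethyl-2-[(E)-prop-1-enyl]-1,3,2-dioxaborolane | C/C=C/B1OC(C)(C)C(C)(C)O1 | starting material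
6 | (2R)-2-{2,6-dimethoxy-4-[(E)-prop-1-enyl]phenoxy}propan-1-ol | C/C=C/c1cc(OC)c(O[C@H](C)CO)c(OC)c1 | intermediate
7 | (2R)-2-{2,6-dimethoxy-4-[(E)-prop-1-enyl]phenoxy}propyl 4-methylbenzenesulfonate | C/C=C/c1cc(OC)c(O[C@H](C)COS(=O)(=O)c2ccc(C)cc2)c(OC)c1 | intermediate
8 | tert-butyl[(2R)-2-(4-bromo-2,6-dimethoxyphenoxy)propoxy]dimethylsilane | COc1cc(Br)cc(OC)c1O[C@H](C)CO[Si](C)(C)C(C)(C)C | intermediate
9 | [4-{[(2R)-1-(tert-butyldimethylsilyloxy)propan-2-yl]oxy}-3,5-dimethoxyphenyl]magnesium bromide | COc1cc([Mg]Br)cc(OC)c1O[C@H](C)CO[Si](C)(C)C(C)(C)C | intermediate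
10 | tert-butyl{(2R)-2-[2,6-dimethoxy-4-((2R)-2-{2,6-dimethoxy-4-[(E)-prop-1-enyl]phenoxy}propyl)phenoxy]propoxy}dimethylsilane | C/C=C/c1cc(OC)c(O[C@H](C)Cc2cc(OC)c(O[C@H](C)CO[Si](C)(C)C(C)(C)C)c(OC)c2)c(OC)c1 | intermediate
11 | (2R)-2-[2,6-dimethoxy-4-((2R)-2-{2,6-dimethoxy-4-[(E)-prop-1-enyl]phenoxy}propyl)phenoxy]propan-1-ol | C/C=C/c1cc(OC)c(O[C@H](C)Cc2cc(OC)c(O[C@H](C)CO)c(OC)c2)c(OC)c1 | intermediate
12 | (2R)-2-[2,6-dimethoxy-4-((2R)-2-{2,6-dimethoxy-4-[(E)-prop-1-enyl]phenoxy}propyl)phenoxy]propanal | C/C=C/c1cc(OC)c(O[C@H](C)Cc2cc(OC)c(O[C@H](C)C=O)c(OC)c2)c(OC)c1 | intermediate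
13 | (3,4,5-trimethoxyphenyl)magnesium bromide | COc1cc([Mg]Br)cc(OC)c1OC | starting material
14 | triisopropoxy(3,4,5-trimethoxyphenyl)titanium | COc1cc(cc(OC)c1OC)[Ti](OC(C)C)(OC(C)C)OC(C)C | intermediate
15 | triisopropoxytitanium (1S,2R)-2-{2,6-dimethoxy-4-[(2R)-2-{2,6-dimethoxy-4-[(E)-prop-1-enyl]phenoxy}propyl]phenoxy}-1-(3,4,5-trimethoxyphenyl)propan-1-olate | C/C=C/c1cc(OC)c(O[C@H](C)Cc2cc(OC)c(O[C@H](C)[C@@H](O[Ti](OC(C)C)(OC(C)C)OC(C)C)c3cc(OC)c(OC)c(OC)c3)c(OC)c2)c(OC)c1 | intermediate
16 | (1S,2R)-2-{2,6-dimethoxy-4-[(2R)-2-{2,6-dimethoxy-4-[(E)-prop-1-enyl]phenoxy}propyl]phenoxy}-1-(3,4,5-trimethoxyphenyl)propyl acetate | C/C=C/c1cc(OC)c(O[C@H](C)Cc2cc(OC)c(O[C@H](C)[C@@H](OC(C)=O)c3cc(OC)c(OC)c(OC)c3)c(OC)c2)c(OC)c1 | target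

Total step count: 9. Longest linear sequence: 8 (steps 1, 2, 3, 4, 6, 7, 8, 9).

**Steps most likely to fail**

Step 9. The risk is insufficient facial selectivity in the aryl transfer (catalyst and substrate not reinforcing as expected, or a competing chelated pathway through the ring B methoxy groups) or incomplete acetylation of the titanium alkoxide. The fallback sets out from 12 and separates C–C bond formation from stereocontrol:
- 13 would be added without titanium or Ac2O to give the C1-epimeric carbinol mixture (2R)-2-{2,6-dimethoxy-4-[(2R)-2-{2,6-dimethoxy-4-[(E)-prop-1-enyl]phenoxy}propyl]phenoxy}-1-(3,4,5-trimethoxyphenyl)propan-1-ol F1.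
- Dess–Martin oxidation would give the ketone (2R)-2-{2,6-dimethoxy-4-[(2R)-2-{2,6-dimethoxy-4-[(E)-prop-1-enyl]phenoxy}propyl]phenoxy}-1-(3,4,5-trimethoxyphenyl)propan-1-one F2, the same compound as A3 but reached here without a Mitsunobu step.
- Catalyst-controlled asymmetric transfer hydrogenation with RuCl(p-cymene)[(R,R)-TsDPEN] and HCO2H/Et3N should set C7 independently of chelation and give the (1S,2R)-configured propan-1-ol F3.
- Acetylation with Ac2O/DMAP returns to the route at 16.

Step 6. The risk is slow displacement at the β-branched, β-oxygenated CH2–OTs carbon, so that attack of the Grignard reagent at sulfur or elimination to the isopropenyl ether takes over. The fallback sets out from 7 and reverses the polarity of the union: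
- Copper-catalysed borylation (CuI, PPh3, LiOMe, B2pin2, DMF) would give 2-[(2R)-2-{2,6-dimethoxy-4-[(E)-prop-1-enyl]phenoxy}propyl]-4,4,5,5-tetramethyl-1,3,2-dioxaborolane F4.
- KHF2 would convert it into potassium trifluoro[(2R)-2-{2,6-dimethoxy-4-[(E)-prop-1-enyl]phenoxy}propyl]borate F5.
- Suzuki–Miyaura coupling of F5 with aryl bromide 8 (Pd(OAc)2, RuPhos, K2CO3, toluene/H2O, 80 °C) returns to the route at 10.

Step 8. The risk is enolisation of the α-aryloxy aldehyde during oxidation, isolation or storage, with loss of configuration at C8. The fallback sets out from 11 and avoids the aldehyde altogether: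
- Oxidation with TEMPO (cat.) and PhI(OAc)2 in MeCN/H2O would give (2R)-2-[2,6-dimethoxy-4-((2R)-2-{2,6-dimethoxy-4-[(E)-prop-1-enyl]phenoxy}propyl)phenoxy]propanoic acid F6.
- Carbodiimide coupling with MeNHOMe·HCl would give the configurationally robust (2R)-N-methoxy-N-methyl-2-[2,6-dimethoxy-4-((2R)-2-{2,6-dimethoxy-4-[(E)-prop-1-enyl]phenoxy}propyl)phenoxy]propanamide F7.
- Addition of 13 to F7 would give the ketone F2, which is reduced to F3 and acetylated as in the fallback to step 9, returning to the route at 16.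

**Further compounds**

F1 | step 9 | (2R)-2-{2,6-dimethoxy-4-[(2R)-2-{2,6-dimethoxy-4-[(E)-prop-1-enyl]phenoxy}propyl]phenoxy}-1-(3,4,5-trimethoxyphenyl)propan-1-ol, mixture of C1 epimers | C/C=C/c1cc(OC)c(O[C@H](C)Cc2cc(OC)c(O[C@H](C)C(O)c3cc(OC)c(OC)c(OC)c3)c(OC)c2)c(OC)c1
F2 | step 9 | (2R)-2-{2,6-dimethoxy-4-[(2R)-2-{2,6-dimethoxy-4-[(E)-prop-1-enyl]phenoxy}propyl]phenoxy}-1-(3,4,5-trimethoxyphenyl)propan-1-one | C/C=C/c1cc(OC)c(O[C@H](C)Cc2cc(OC)c(O[C@H](C)C(=O)c3cc(OC)c(OC)c(OC)c3)c(OC)c2)c(OC)c1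
F3 | step 9 | (1S,2R)-2-{2,6-dimethoxy-4-[(2R)-2-{2,6-dimethoxy-4-[(E)-prop-1-enyl]phenoxy}propyl]phenoxy}-1-(3,4,5-trimethoxyphenyl)propan-1-ol | C/C=C/c1cc(OC)c(O[C@H](C)Cc2cc(OC)c(O[C@H](C)[C@@H](O)c3cc(OC)c(OC)c(OC)c3)c(OC)c2)c(OC)c1
F4 | step 6 | 2-[(2R)-2-{2,6-dimethoxy-4-[(E)-prop-1-enyl]phenoxy}propyl]-4,4,5,5-tetramethyl-1,3,2-dioxaborolane | C/C=C/c1cc(OC)c(O[C@H](C)CB2OC(C)(C)C(C)(C)O2)c(OC)c1
F5 | step 6 | potassium trifluoro[(2R)-2-{2,6-dimethoxy-4-[(E)-prop-1-enyl]phenoxy}propyl]borate | C/C=C/c1cc(OC)c(O[C@H](C)C[B-](F)(F)F)c(OC)c1.[K+]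
F6 | step 8 | (2R)-2-[2,6-dimethoxy-4-((2R)-2-{2,6-dimethoxy-4-[(E)-prop-1-enyl]phenoxy}propyl)phenoxy]propanoic acid | C/C=C/c1cc(OC)c(O[C@H](C)Cc2cc(OC)c(O[C@H](C)C(=O)O)c(OC)c2)c(OC)c1
F7 | step 8 | (2R)-N-methoxy-N-methyl-2-[2,6-dimethoxy-4-((2R)-2-{2,6-dimethoxy-4-[(E)-prop-1-enyl]phenoxy}propyl)phenoxy]propanamide | C/C=C/c1cc(OC)c(O[C@H](C)Cc2cc(OC)c(O[C@H](C)C(=O)N(C)OC)c(OC)c2)c(OC)c1
A1 | direct plan | (2S)-1-[4-(tert-butyldimethylsilyloxy)-3,5-dimethoxyphenyl]propan-2-ol | C[C@H](O)Cc1cc(OC)c(O[Si](C)(C)C(C)(C)C)c(OC)c1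
A2 | direct plan | (2S)-2-hydroxy-1-(3,4,5-trimethoxyphenyl)propan-1-one | COc1cc(cc(OC)c1OC)C(=O)[C@H](C)O
A3 | direct plan | (2R)-2-{2,6-dimethoxy-4-[(2R)-2-{2,6-dimethoxy-4-[(E)-prop-1-enyl]phenoxy}propyl]phenoxy}-1-(3,4,5-trimethoxyphenyl)propan-1-one | C/C=C/c1cc(OC)c(O[C@H](C)Cc2cc(OC)c(O[C@H](C)C(=O)c3cc(OC)c(OC)c(OC)c3)c(OC)c2)c(OC)c1
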